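**Retrosynthetic overview**
1. Glycybridin C (19) comes from its silyl ether 18 by O–Si cleavage at the carbinol oxygen.
2. 18 comes from the bis(1,1-dimethylallyl) ether 16 by two aromatic Claisen shifts. The feature used is that each prenyl group sits on a ring carbon ortho to a phenolic oxygen: C3 of ring A (between O2 and O4 of the 2,4-dihydroxybenzoyl ring) and C3 of ring B (next to O4 of the 4-hydroxybenzyl ring). Both aryl–CH2 bonds can therefore be made from O–CMe2–CH=CH2 ethers.
3. 16 comes from triphenol 13 by O-alkylation of the two non-chelated phenols with 3-chloro-3-methylbut-1-yne (14), then Lindlar semihydrogenation.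
4. 13 comes from forming the aryl–C(=O) bond: the aryllithium from dibenzylated 4-bromoresorcinol (9) adds to Weinreb amide 7, made from D-tyrosine (1) through (R)-4-hydroxyphenyllactic acid, which carries the only stereocentre.
5. No ring is formed anywhere; both benzene rings are bought and only joined and decorated.

Key step: step 10

Remark on the chemistry: ring A is taken as the 2,4-dihydroxybenzoyl ring and ring B as the 4-hydroxybenzyl ring. The carbinol carbon (C2 of the propan-1-one chain) is (R), the same spatial arrangement as C2 of D-tyrosine, so the deamination in step 1 must proceed with net retention.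

**Route**

Step 1
Reactants: 1 D-tyrosine
Product: 4 (R)-2-hydroxy-3-(4-hydroxyphenyl)propanoic acid, via diazonium carboxylate 2 (not isolated), via alpha-lactone 3 (not isolated)
Conditions: NaNO2, 1 M aq. H2SO4, 0 °C → rt
Reagents that add atoms: water, O
Why: Diazotisation of the alpha-amino acid (nitrous acid deamination) gives the diazonium carboxylate, whose carboxylate displaces N2 with inversion to the alpha-lactone, and water opens this with a second inversion, so the (R) configuration of D-tyrosine is retained at C2.

Step 2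
Reactants: 4 (R)-2-hydroxy-3-(4-hydroxyphenyl)propanoic acid
Product: 5 benzyl (R)-3-[4-(benzyloxy)phenyl]-2-hydroxypropanoate
Conditions: BnBr (2.2 equiv), K2CO3, DMF, rt
Reagents that add atoms: benzyl bromide, BrCc1ccccc1
Why: Carbonate deprotonates only the carboxylic acid and the phenol, so Williamson-type O-benzylation should give the benzyl ester and the aryl benzyl ether in one operation while the secondary alcohol and its stereocentre are left alone.

Step 3
Reactants: 5 benzyl (R)-3-[4-(benzyloxy)phenyl]-2-hydroxypropanoate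
Product: 6 benzyl (R)-3-[4-(benzyloxy)phenyl]-2-[(tert-butyldimethylsilyl)oxy]propanoate
Conditions: TBSCl, imidazole, DMF, rt
Reagents that add atoms: tert-butyldimethylsilyl chloride, CC(C)(C)[Si](C)(C)Cl
Why: Imidazole-promoted silylation of the secondary alcohol is standard, and the silyl ether is kept to the last step because it blocks enediol and alpha-ketol isomerisation of the later alpha-oxy ketone.

Step 4
Reactants: 6 benzyl (R)-3-[4-(benzyloxy)phenyl]-2-[(tert-butyldimethylsilyl)oxy]propanoate
Product: 7 (R)-3-[4-(benzyloxy)phenyl]-2-[(tert-butyldimethylsilyl)oxy]-N-methoxy-N-methylpropanamide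
Conditions: MeNHOMe·HCl, iPrMgCl, THF, −20 → 0 °C
Reagents that add atoms: N,O-dimethylhydroxylamine hydrochloride, Cl.CNOC
Why: Weinreb amide formation by aminolysis of the ester with the chloromagnesium amide made in the flask, a nucleophile that is too weakly basic at low temperature to enolise the hindered alpha-silyloxy ester, so the (R) centre is kept.

Step 5
Reactants: 8 4-bromoresorcinol
Product: 9 2,4-bis(benzyloxy)-1-bromobenzene
Conditions: BnBr (2.2 equiv), K2CO3, DMF, 50 °C
Reagents that add atoms: benzyl bromide, BrCc1ccccc1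
Why: Twofold Williamson ether synthesis on both phenols gives an aryl bromide whose oxygen substituents tolerate bromine–lithium exchange at low temperature.

Step 6
Reactants: 9 2,4-bis(benzyloxy)-1-bromobenzene; 7 (R)-3-[4-(benzyloxy)phenyl]-2-[(tert-butyldimethylsilyl)oxy]-N-methoxy-N-methylpropanamide
Product: 12 (R)-1-[2,4-bis(benzyloxy)phenyl]-3-[4-(benzyloxy)phenyl]-2-[(tert-butyldimethylsilyl)oxy]propan-1-one, via 2,4-bis(benzyloxy)phenyllithium 10 (not isolated), via tetrahedral lithium hemiaminal alkoxide 11 (not isolated)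
Conditions: 9, n-BuLi, THF, −78 °C; then 7, −78 → −20 °C; aq. NH4Cl
Reagents that add atoms: none
Why: Bromine–lithium exchange followed by the Weinreb ketone synthesis forms the aryl–C(=O) bond; the chelated tetrahedral adduct survives until the quench, so no second addition occurs, and the low temperature disfavours deprotonation at the silyloxy-bearing carbon, so the (R) centre is carried through.

Step 7
Reactants: 12 (R)-1-[2,4-bis(benzyloxy)phenyl]-3-[4-(benzyloxy)phenyl]-2-[(tert-butyldimethylsilyl)oxy]propan-1-one
Product: 13 (R)-2-[(tert-butyldimethylsilyl)oxy]-1-(2,4-dihydroxyphenyl)-3-(4-hydroxyphenyl)propan-1-one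
Conditions: H2 (1 atm), 10% Pd/C, EtOAc, rt
Reagents that add atoms: none
Why: Catalytic hydrogenolysis removes the three benzyl ethers under neutral conditions, while the electron-rich, hydrogen-bonded aryl ketone and the silyl ether are expected to be untouched in ethyl acetate.

Step 8
Reactants: 13 (R)-2-[(tert-butyldimethylsilyl)oxy]-1-(2,4-dihydroxyphenyl)-3-(4-hydroxyphenyl)propan-1-one; 14 3-chloro-3-methylbut-1-yne
Product: 15 (R)-2-[(tert-butyldimethylsilyl)oxy]-1-[2-hydroxy-4-(2-methylbut-3-yn-2-yloxy)phenyl]-3-[4-(2-methylbut-3-yn-2-yloxy)phenyl]propan-1-one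
Conditions: 14 (2.6 equiv), DBU, CuCl2·2H2O (cat.), MeCN, −5 → 0 °C
Reagents that add atoms: none
Why: Copper-catalysed propargylic etherification of phenols with the tertiary propargylic chloride alkylates the ring A 4-hydroxyl and the ring B hydroxyl, whereas the 2-hydroxyl, held in a hydrogen bond to the ketone and flanked by the acyl group, is expected to stay free.

Step 9
Reactants: 15 (R)-2-[(tert-butyldimethylsilyl)oxy]-1-[2-hydroxy-4-(2-methylbut-3-yn-2-yloxy)phenyl]-3-[4-(2-methylbut-3-yn-2-yloxy)phenyl]propan-1-one
Product: 16 (R)-2-[(tert-butyldimethylsilyl)oxy]-1-[2-hydroxy-4-(2-methylbut-3-en-2-yloxy)phenyl]-3-[4-(2-methylbut-3-en-2-yloxy)phenyl]propan-1-one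
Conditions: H2 (1 atm), Lindlar catalyst (Pd on CaCO3 poisoned with Pb(OAc)2), quinoline, EtOAc, rt
Reagents that add atoms: none
Why: Lindlar semihydrogenation stops the two terminal alkynes at the alkene stage and gives the 1,1-dimethylallyl ethers without touching the ketone or the silyl ether.

Step 10
Reactants: 16 (R)-2-[(tert-butyldimethylsilyl)oxy]-1-[2-hydroxy-4-(2-methylbut-3-en-2-yloxy)phenyl]-3-[4-(2-methylbut-3-en-2-yloxy)phenyl]propan-1-one
Product: 18 (R)-2-[(tert-butyldimethylsilyl)oxy]-1-[2,4-dihydroxy-3-(3-methylbut-2-enyl)phenyl]-3-[4-hydroxy-3-(3-methylbut-2-enyl)phenyl]propan-1-one, via mono-rearranged ring A phenol 17 (not isolated)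
Conditions: PhNEt2 (degassed), 170–190 °C, Ar, shortest time needed; amine removed by chromatography
Reagents that add atoms: none
Why: Each aryl 1,1-dimethylallyl ether undergoes a concerted, chair-like [3,3]-sigmatropic shift (aromatic Claisen rearrangement) in which the terminal =CH2 carbon bonds to the ring carbon ortho to oxygen while the O–CMe2 bond breaks, so the branched ether is transposed into a linear 3-methylbut-2-enyl group and proton transfer returns the phenol; the closest known reaction type is the rearrangement of 4-O-(1,1-dimethylallyl) ethers of 2-hydroxyaryl ketones to 3-prenyl-2,4-dihydroxyaryl ketones. Two C–C bonds are formed (C3–CH2 on ring A and C3–CH2 on ring B), no ring is closed and no stereocentre is created; the (R) carbinol carbon is a spectator whose oxygen stays silylated so that it cannot isomerise through an enediol. The selectivity needed is C3 over C5 on ring A: the hydrogen bond between the 2-hydroxyl and the ketone fixes the ring in the form with more double-bond character between C3 and C4, so the allyl terminus is delivered to C3, and 17, in which ring A has already shifted, is expected to build up first because the acyl-stabilised phenoxide is the better leaving fragment in the polarised transition state. On ring B the two carbons ortho to the ether oxygen are equivalent, so only one product can form there. The geminal methyl groups weaken the O–C bond and should let both shifts run below 200 °C, and the basic amine solvent keeps the medium free of acid, which would otherwise add the new phenols across the prenyl double bonds to give 2,2-dimethylchromans.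

Step 11
Reactants: 18 (R)-2-[(tert-butyldimethylsilyl)oxy]-1-[2,4-dihydroxy-3-(3-methylbut-2-enyl)phenyl]-3-[4-hydroxy-3-(3-methylbut-2-enyl)phenyl]propan-1-one
Product: 19 glycybridin C
Conditions: HF·pyridine, excess pyridine, THF, 0 °C → rt
Reagents that add atoms: none
Why: Fluoride-driven desilylation (Si–F bond formation) frees the secondary alcohol, and the pyridine-buffered reagent is neither basic enough to enolise the alpha-hydroxy ketone nor acidic enough to cyclise the ortho-prenylphenols, so the (R) centre and both prenyl groups should survive.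

**Compound list**
1 | D-tyrosine | N[C@H](Cc1ccc(O)cc1)C(=O)O | starting material
2 | (R)-1-carboxylato-2-(4-hydroxyphenyl)ethanediazonium (diazonium carboxylate, not isolated) | N#[N+][C@H](Cc1ccc(O)cc1)C(=O)[O-] | intermediate
3 | (S)-3-(4-hydroxybenzyl)oxiran-2-one (alpha-lactone, not isolated) | O=C1O[C@H]1Cc1ccc(O)cc1 | intermediate
4 | (R)-2-hydroxy-3-(4-hydroxyphenyl)propanoic acid | O[C@H](Cc1ccc(O)cc1)C(=O)O | intermediate
5 | benzyl (R)-3-[4-(benzyloxy)phenyl]-2-hydroxypropanoate | O[C@H](Cc1ccc(OCc2ccccc2)cc1)C(=O)OCc1ccccc1 | intermediate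
6 | benzyl (R)-3-[4-(benzyloxy)phenyl]-2-[(tert-butyldimethylsilyl)oxy]propanoate | CC(C)(C)[Si](C)(C)O[C@H](Cc1ccc(OCc2ccccc2)cc1)C(=O)OCc1ccccc1 | intermediate
7 | (R)-3-[4-(benzyloxy)phenyl]-2-[(tert-butyldimethylsilyl)oxy]-N-methoxy-N-methylpropanamide | CC(C)(C)[Si](C)(C)O[C@H](Cc1ccc(OCc2ccccc2)cc1)C(=O)N(C)OC | intermediate
8 | 4-bromoresorcinol | Oc1ccc(Br)c(O)c1 | starting material
9 | 2,4-bis(benzyloxy)-1-bromobenzene | Brc1ccc(OCc2ccccc2)cc1OCc1ccccc1 | intermediate
10 | 2,4-bis(benzyloxy)phenyllithium (not isolated) | [Li]c1ccc(OCc2ccccc2)cc1OCc1ccccc1 | intermediate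
11 | lithium alkoxide of the N-methoxy-N-methyl hemiaminal from 10 and 7 (2R; hemiaminal carbon undefined; not isolated) | [Li]OC(N(C)OC)(c1ccc(OCc2ccccc2)cc1OCc1ccccc1)[C@@H](Cc1ccc(OCc2ccccc2)cc1)O[Si](C)(C)C(C)(C)C | intermediate
12 | (R)-1-[2,4-bis(benzyloxy)phenyl]-3-[4-(benzyloxy)phenyl]-2-[(tert-butyldimethylsilyl)oxy]propan-1-one | CC(C)(C)[Si](C)(C)O[C@H](Cc1ccc(OCc2ccccc2)cc1)C(=O)c1ccc(OCc2ccccc2)cc1OCc1ccccc1 | intermediate
13 | (R)-2-[(tert-butyldimethylsilyl)oxy]-1-(2,4-dihydroxyphenyl)-3-(4-hydroxyphenyl)propan-1-one | CC(C)(C)[Si](C)(C)O[C@H](Cc1ccc(O)cc1)C(=O)c1ccc(O)cc1O | intermediate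
14 | 3-chloro-3-methylbut-1-yne | CC(C)(Cl)C#C | starting material
15 | (R)-2-[(tert-butyldimethylsilyl)oxy]-1-[2-hydroxy-4-(2-methylbut-3-yn-2-yloxy)phenyl]-3-[4-(2-methylbut-3-yn-2-yloxy)phenyl]propan-1-one | CC(C)(C)[Si](C)(C)O[C@H](Cc1ccc(OC(C)(C)C#C)cc1)C(=O)c1ccc(OC(C)(C)C#C)cc1O | intermediate
16 | (R)-2-[(tert-butyldimethylsilyl)oxy]-1-[2-hydroxy-4-(2-methylbut-3-en-2-yloxy)phenyl]-3-[4-(2-methylbut-3-en-2-yloxy)phenyl]propan-1-one | CC(C)(C)[Si](C)(C)O[C@H](Cc1ccc(OC(C)(C)C=C)cc1)C(=O)c1ccc(OC(C)(C)C=C)cc1O | intermediate
17 | (R)-2-[(tert-butyldimethylsilyl)oxy]-1-[2,4-dihydroxy-3-(3-methylbut-2-enyl)phenyl]-3-[4-(2-methylbut-3-en-2-yloxy)phenyl]propan-1-one (not isolated) | CC(C)(C)[Si](C)(C)O[C@H](Cc1ccc(OC(C)(C)C=C)cc1)C(=O)c1ccc(O)c(CC=C(C)C)c1O | intermediate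
18 | (R)-2-[(tert-butyldimethylsilyl)oxy]-1-[2,4-dihydroxy-3-(3-methylbut-2-enyl)phenyl]-3-[4-hydroxy-3-(3-methylbut-2-enyl)phenyl]propan-1-one | CC(C)(C)[Si](C)(C)O[C@H](Cc1ccc(O)c(CC=C(C)C)c1)C(=O)c1ccc(O)c(CC=C(C)C)c1O | intermediate
19 | glycybridin C, (R)-1-[2,4-dihydroxy-3-(3-methylbut-2-enyl)phenyl]-2-hydroxy-3-[4-hydroxy-3-(3-methylbut-2-enyl)phenyl]propan-1-one | CC(C)=CCc1cc(C[C@@H](O)C(=O)c2ccc(O)c(CC=C(C)C)c2O)ccc1O | target

**Step count**
Total: 11 steps. Longest linear sequence: 10 steps (steps 1–4 and 6–11); step 5 is the one-step side branch.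

**Steps most likely to fail**

1. Step 10. The tertiary allyl groups may be lost thermally as isoprene, returning the phenols, before the sigmatropic shift is complete. Part of the ring A shift may go to C5 instead of C3. Long heating may also erode the (R) centre through slow enolisation of the alpha-silyloxy ketone. The fallback swaps the labile tertiary ethers for simple allyl ethers and builds the prenyl groups afterwards by olefin metathesis.
 - It sets out from 13, which is O-allylated at the two non-chelated phenols (allyl bromide, K2CO3, acetone, reflux) to give (R)-1-[4-(allyloxy)-2-hydroxyphenyl]-3-[4-(allyloxy)phenyl]-2-[(tert-butyldimethylsilyl)oxy]propan-1-one F1.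
 - F1 is heated in PhNEt2 at about 200 °C. Allyl ethers cannot fragment to a diene, and 4-allyloxy-2-hydroxyaryl ketones are the classical case of C3-selective Claisen rearrangement. This should give (R)-1-(3-allyl-2,4-dihydroxyphenyl)-3-(3-allyl-4-hydroxyphenyl)-2-[(tert-butyldimethylsilyl)oxy]propan-1-one F2.
 - Twofold cross-metathesis of F2 with excess 2-methylbut-2-ene, using second-generation Grubbs catalyst (H2IMes)(PCy3)Cl2Ru=CHPh in CH2Cl2 at rt to 40 °C, converts both allyl groups into prenyl groups. The fallback comes back to the route at 18.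

2. Step 8. Alkylation of the two phenols by the hindered tertiary electrophile may be incomplete, the chelated 2-hydroxyl may be attacked, and excess DBU may epimerise the carbon next to the ketone. The fallback makes the tertiary allyl ethers directly under neutral conditions by palladium-catalysed allylic substitution, which replaces steps 8 and 9.
 - The reagent tert-butyl 2-methylbut-3-en-2-yl carbonate F3 is prepared from 2-methylbut-3-en-2-ol and Boc2O.
 - Setting out from 13, treatment with F3 and Pd(PPh3)4 (zerovalent palladium) in THF at 0 °C should give decarboxylative O-allylation of the two free, non-chelated phenols at the more substituted allyl terminus. This comes back to the route at 16.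

3. Step 6. The aryllithium may abstract the proton at the silyloxy-bearing carbon of the amide instead of adding to the hindered carbonyl, and the ortho-benzyloxy aryllithium may decay by benzylic metalation if the mixture warms before addition is complete. The fallback replaces acylation by addition to a far more electrophilic aldehyde, followed by oxidation.
 - It sets out from 7, which is reduced (DIBAL-H, THF, −78 °C) to (R)-3-[4-(benzyloxy)phenyl]-2-[(tert-butyldimethylsilyl)oxy]propanal F4, used at once without purification.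
 - Aryllithium 10 (from 9 and n-BuLi at −78 °C) is added to F4 to give (2R)-1-[2,4-bis(benzyloxy)phenyl]-3-[4-(benzyloxy)phenyl]-2-[(tert-butyldimethylsilyl)oxy]propan-1-ol F5 as a mixture at C1, which is of no consequence.
 - Dess–Martin periodinane with NaHCO3 in CH2Cl2 oxidises F5 to the ketone, coming back to the route at 12.

**Further compounds**
F1 | step 10 | (R)-1-[4-(allyloxy)-2-hydroxyphenyl]-3-[4-(allyloxy)phenyl]-2-[(tert-butyldimethylsilyl)oxy]propan-1-one | CC(C)(C)[Si](C)(C)O[C@H](Cc1ccc(OCC=C)cc1)C(=O)c1ccc(OCC=C)cc1O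
F2 | step 10 | (R)-1-(3-allyl-2,4-dihydroxyphenyl)-3-(3-allyl-4-hydroxyphenyl)-2-[(tert-butyldimethylsilyl)oxy]propan-1-one | CC(C)(C)[Si](C)(C)O[C@H](Cc1ccc(O)c(CC=C)c1)C(=O)c1ccc(O)c(CC=C)c1O
F3 | step 8 | tert-butyl 2-methylbut-3-en-2-yl carbonate | CC(C)(C)OC(=O)OC(C)(C)C=C
F4 | step 6 | (R)-3-[4-(benzyloxy)phenyl]-2-[(tert-butyldimethylsilyl)oxy]propanal | CC(C)(C)[Si](C)(C)O[C@H](Cc1ccc(OCc2ccccc2)cc1)C=O
F5 | step 6 | (2R)-1-[2,4-bis(benzyloxy)phenyl]-3-[4-(benzyloxy)phenyl]-2-[(tert-butyldimethylsilyl)oxy]propan-1-ol | CC(C)(C)[Si](C)(C)O[C@H](Cc1ccc(OCc2ccccc2)cc1)C(O)c1ccc(OCc2ccccc2)cc1OCc1ccccc1
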